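**Plan**

- Retrosynthesis: the two MOM ethers come off last. The C2–H and C3–H bonds are then removed (flavanone back to flavone). The flavone is cut at C4a–C4, C4–C3 and O1–C2 into a ring A ortho-iodophenol, carbon monoxide and a ring B arylacetylene.
- Enabling feature: C4 is one carbonyl carbon lying between C4a of ring A and the C3–C2 pair that carries ring B, and O1 sits on C8a next to C4a. A 2-halophenol, CO and a terminal alkyne therefore map onto ring C atom for atom, and the halogen alone decides the ring A regiochemistry.
- Ring A piece: 4-iodoresorcinol is mono-protected, O-allylated and rearranged (Claisen) to the only free ortho carbon, the future C8; cross-metathesis then turns allyl into prenyl. Iodine is used instead of bromine because ortho-iodophenols are the established substrates for carbonylative annulation, whereas an electron-rich ortho-bromophenol would add to palladium too slowly.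
- Ring B piece: 3,5-dibromo-4-hydroxybenzaldehyde is MOM-protected, doubly prenylated by Stille coupling and homologated to the terminal alkyne.
- Rings A and B are bought as benzenes; ring C is closed last as the achiral flavone. The only stereocentre, C2 (S), comes from a ligand-controlled CuH 1,4-reduction of the flavone, and mild acid then frees both phenols.

Key step: step 8

Assumption: (S)-DTBM-SEGPHOS is written as the ligand enantiomer that delivers hydride to the C2 face leading to 2S; should the sense of induction prove opposite, (R)-DTBM-SEGPHOS is used with nothing else changed. Flavonoid numbering is used throughout, and prenyl means 3-methylbut-2-en-1-yl.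

**Route**

Step 1
Reactants: 1 4-iodobenzene-1,3-diol (4-iodoresorcinol)
Product: 2 2-iodo-5-(methoxymethoxy)phenol
Conditions: MOMCl (1.0 equiv), i-Pr2NEt, CH2Cl2, −10 to 0 °C
Reagents that add atoms: chloromethyl methyl ether (MOMCl), COCCl
Why: O-alkylation to the MOM ether (Williamson type) is expected at the hydroxyl para to iodine, because the hydroxyl ortho to iodine is shielded and its phenoxide is the weaker nucleophile, and limiting MOMCl keeps the bis-ether low, with chromatography removing it and any regioisomer.

Step 2
Reactants: 2 2-iodo-5-(methoxymethoxy)phenol; 3 allyl bromide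
Product: 4 1-iodo-4-(methoxymethoxy)-2-(prop-2-en-1-yloxy)benzene
Conditions: K2CO3, acetone, reflux
Reagents that add atoms: none
Why: Williamson ether synthesis on the one remaining phenol with a reactive allylic bromide, under conditions that leave the aryl iodide and the MOM acetal untouched.

Step 3
Reactants: 4 1-iodo-4-(methoxymethoxy)-2-(prop-2-en-1-yloxy)benzene
Product: 5 6-iodo-3-(methoxymethoxy)-2-(prop-2-en-1-yl)phenol
Conditions: PhNEt2, 190 °C
Reagents that add atoms: none
Why: Aromatic Claisen rearrangement ([3,3]-sigmatropic shift, then tautomerisation): the ortho carbon bearing iodine cannot re-aromatise, so the allyl group should end on the carbon between the two oxygens, the future C8, while the amine solvent buffers the new phenol against acid-induced cyclisation.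

Step 4
Reactants: 5 6-iodo-3-(methoxymethoxy)-2-(prop-2-en-1-yl)phenol; 6 2-methylbut-2-ene
Product: 7 6-iodo-3-(methoxymethoxy)-2-(3-methylbut-2-en-1-yl)phenol
Conditions: second-generation Grubbs catalyst RuCl2(=CHPh)(H2IMes)(PCy3) (3 mol%), 2-methylbut-2-ene (excess)/CH2Cl2, 35 °C
Reagents that add atoms: none
Why: Olefin cross-metathesis of a terminal allyl arene with a large excess of 2-methylbut-2-ene, which is the standard way to turn ortho-allylphenols into ortho-prenylphenols with loss of propene and tolerates free phenols and aryl iodides.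

Step 5
Reactants: 8 3,5-dibromo-4-hydroxybenzaldehyde
Product: 9 3,5-dibromo-4-(methoxymethoxy)benzaldehyde
Conditions: MOMCl, i-Pr2NEt, CH2Cl2, 0 °C to rt
Reagents that add atoms: chloromethyl methyl ether (MOMCl), COCCl
Why: MOM ether formation on an acidic phenol, in which the small and very reactive chloromethyl ether overcomes the two flanking bromines and the aldehyde is inert.

Step 6
Reactants: 9 3,5-dibromo-4-(methoxymethoxy)benzaldehyde; 10 tributyl(3-methylbut-2-en-1-yl)stannane
Product: 11 4-(methoxymethoxy)-3,5-bis(3-methylbut-2-en-1-yl)benzaldehyde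
Conditions: Pd(PPh3)4 (10 mol%), stannane (2.5 equiv), DMF, 100 °C
Reagents that add atoms: none
Why: Two-fold Stille coupling of an aryl dibromide with an allylic stannane, in which the allyl–palladium intermediate equilibrates and reductive elimination is expected at the less substituted terminus to give the linear prenyl groups, with the aldehyde and MOM ether tolerated.

Step 7
Reactants: 11 4-(methoxymethoxy)-3,5-bis(3-methylbut-2-en-1-yl)benzaldehyde
Product: 12 5-ethynyl-2-(methoxymethoxy)-1,3-bis(3-methylbut-2-en-1-yl)benzene
Conditions: MeC(O)C(N2)P(O)(OMe)2, K2CO3, MeOH, 0 °C to rt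
Reagents that add atoms: dimethyl (1-diazo-2-oxopropyl)phosphonate (Ohira–Bestmann reagent), CC(=O)C(=[N+]=[N-])P(=O)(OC)OC
Why: Seyferth–Gilbert homologation in the Ohira–Bestmann variant, which converts non-enolisable aryl aldehydes into terminal alkynes under mild carbonate/methanol conditions that spare MOM ethers and prenyl groups.

Step 8
Reactants: 7 6-iodo-3-(methoxymethoxy)-2-(3-methylbut-2-en-1-yl)phenol; 12 5-ethynyl-2-(methoxymethoxy)-1,3-bis(3-methylbut-2-en-1-yl)benzene; 13 carbon monoxide
Product: 16 7,4'-bis(methoxymethoxy)-8,3',5'-tris(3-methylbut-2-en-1-yl)flavone, via ynone 14 (not isolated), via enaminone 15 (not isolated)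
Conditions: PdCl2(dppf) (5 mol%), CO (20 bar), Et2NH, 120 °C
Reagents that add atoms: none
Why: PdCl2(dppf) is reduced in situ to zerovalent palladium, which inserts into the C4a–I bond of 7; CO insertion gives an aroyl complex of divalent palladium, the amine-deprotonated alkyne 12 is transferred to the metal and reductive elimination forms C4–C3, so that C4a–C4 and C4–C3 are both in place in ynone 14. Et2NH then adds in conjugate fashion to 14 to give enaminone 15, and the ortho phenol attacks the amine-bearing carbon with loss of Et2NH, forming O1–C2. The closest known reaction type is the palladium-catalysed carbonylative Sonogashira coupling and annulation of ortho-iodophenols with terminal arylacetylenes to flavones. Ring C closes by a 6-endo addition–elimination at C2, and no stereocentre is formed because the product is a planar 4H-chromen-4-one. The step needs carbonylative over direct alkynylation (the latter would end in a 2-arylbenzofuran), which CO pressure, a bidentate phosphine and the absence of a copper co-catalyst should secure, and it needs flavone over aurone, which the secondary amine secures because its enaminone can only be closed by oxygen attack at C2. Regiochemistry on ring A needs no control, since iodine sits on C4a next to the only free hydroxyl and the prenyl group already occupies the other ortho carbon.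

Step 9
Reactants: 16 7,4'-bis(methoxymethoxy)-8,3',5'-tris(3-methylbut-2-en-1-yl)flavone
Product: 17 (2S)-7,4'-bis(methoxymethoxy)-8,3',5'-tris(3-methylbut-2-en-1-yl)flavanone
Conditions: Cu(OAc)2·H2O (5 mol%), (S)-DTBM-SEGPHOS (5.5 mol%), (EtO)2MeSiH, t-BuOH, THF, 0 °C to rt
Reagents that add atoms: none
Why: Copper-hydride-catalysed asymmetric conjugate (1,4-) reduction of the chromone enone, in which the bisphosphine-ligated hydride of monovalent copper, generated from Cu(OAc)2 and the silane, adds hydride to C2 on the face left open by the chiral ligand and so sets 2S, after which t-BuOH protonates the copper enolate at C3 and turns the catalyst over, while the unactivated trisubstituted prenyl alkenes and the MOM ethers do not react.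

Step 10
Reactants: 17 (2S)-7,4'-bis(methoxymethoxy)-8,3',5'-tris(3-methylbut-2-en-1-yl)flavanone
Product: 18 sophoranone, (2S)-7,4'-dihydroxy-8,3',5'-tris(3-methylbut-2-en-1-yl)flavanone
Conditions: 3 M aq. HCl, MeOH–THF, rt to 40 °C
Reagents that add atoms: none
Why: Acid-catalysed cleavage of the two MOM acetals (transacetalisation to dimethoxymethane in methanol) should proceed at or just above room temperature, where the C2 centre, which is lost only through reversible oxa-Michael ring opening under stronger acid or base, and the prenyl double bonds are expected to persist.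

**Compound list**

1 | 4-iodobenzene-1,3-diol (4-iodoresorcinol) | Oc1ccc(I)c(O)c1 | starting material
2 | 2-iodo-5-(methoxymethoxy)phenol | COCOc1ccc(I)c(O)c1 | intermediate
3 | allyl bromide (3-bromoprop-1-ene) | C=CCBr | starting material
4 | 1-iodo-4-(methoxymethoxy)-2-(prop-2-en-1-yloxy)benzene | COCOc1ccc(I)c(OCC=C)c1 | intermediate
5 | 6-iodo-3-(methoxymethoxy)-2-(prop-2-en-1-yl)phenol | COCOc1ccc(I)c(O)c1CC=C | intermediate
6 | 2-methylbut-2-ene | CC=C(C)C | starting material
7 | 6-iodo-3-(methoxymethoxy)-2-(3-methylbut-2-en-1-yl)phenol | COCOc1ccc(I)c(O)c1CC=C(C)C | intermediate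
8 | 3,5-dibromo-4-hydroxybenzaldehyde | O=Cc1cc(Br)c(O)c(Br)c1 | starting material
9 | 3,5-dibromo-4-(methoxymethoxy)benzaldehyde | COCOc1c(Br)cc(C=O)cc1Br | intermediate
10 | tributyl(3-methylbut-2-en-1-yl)stannane (prenyltributyltin) | CCCC[Sn](CCCC)(CCCC)CC=C(C)C | starting material
11 | 4-(methoxymethoxy)-3,5-bis(3-methylbut-2-en-1-yl)benzaldehyde | COCOc1c(CC=C(C)C)cc(C=O)cc1CC=C(C)C | intermediate
12 | 5-ethynyl-2-(methoxymethoxy)-1,3-bis(3-methylbut-2-en-1-yl)benzene | COCOc1c(CC=C(C)C)cc(C#C)cc1CC=C(C)C | intermediate
13 | carbon monoxide | [C-]#[O+] | starting material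
14 | 1-[2-hydroxy-4-(methoxymethoxy)-3-(3-methylbut-2-en-1-yl)phenyl]-3-[4-(methoxymethoxy)-3,5-bis(3-methylbut-2-en-1-yl)phenyl]prop-2-yn-1-one (ynone, formed in the flask) | COCOc1ccc(C(=O)C#Cc2cc(CC=C(C)C)c(OCOC)c(CC=C(C)C)c2)c(O)c1CC=C(C)C | intermediate
15 | 3-(diethylamino)-1-[2-hydroxy-4-(methoxymethoxy)-3-(3-methylbut-2-en-1-yl)phenyl]-3-[4-(methoxymethoxy)-3,5-bis(3-methylbut-2-en-1-yl)phenyl]prop-2-en-1-one (enaminone, formed in the flask; push–pull double bond of mobile geometry) | CCN(CC)C(=CC(=O)c1ccc(OCOC)c(CC=C(C)C)c1O)c1cc(CC=C(C)C)c(OCOC)c(CC=C(C)C)c1 | intermediate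
16 | 7-(methoxymethoxy)-2-[4-(methoxymethoxy)-3,5-bis(3-methylbut-2-en-1-yl)phenyl]-8-(3-methylbut-2-en-1-yl)-4H-chromen-4-one | CC(C)=CCc1cc(-c2cc(=O)c3ccc(OCOC)c(CC=C(C)C)c3o2)cc(CC=C(C)C)c1OCOC | intermediate
17 | (2S)-7-(methoxymethoxy)-2-[4-(methoxymethoxy)-3,5-bis(3-methylbut-2-en-1-yl)phenyl]-8-(3-methylbut-2-en-1-yl)-2,3-dihydro-4H-chromen-4-one | CC(C)=CCc1cc([C@@H]2CC(=O)c3ccc(OCOC)c(CC=C(C)C)c3O2)cc(CC=C(C)C)c1OCOC | intermediate
18 | sophoranone, (2S)-7-hydroxy-2-[4-hydroxy-3,5-bis(3-methylbut-2-en-1-yl)phenyl]-8-(3-methylbut-2-en-1-yl)-2,3-dihydro-4H-chromen-4-one | CC(C)=CCc1cc([C@@H]2CC(=O)c3ccc(O)c(CC=C(C)C)c3O2)cc(CC=C(C)C)c1O | target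

**Count**

Total steps: 10. Longest linear sequence: 7 steps (steps 1, 2, 3, 4, 8, 9, 10); the ring B branch (steps 5, 6, 7) joins at step 8.

**Steps most likely to fail**

Step 8. The annulation may go wrong in three ways. The alkyne may couple directly at C4a without CO uptake and then cyclise onto the triple bond. Oxidative addition into the electron-rich iodophenol may be too slow. The ynone may close in the 5-exo sense. The fallback makes the same three bonds one at a time without CO gas. It sets out from 7: n-BuLi (2.2 equiv, THF, −78 °C; phenoxide formation, then iodine–lithium exchange) and DMF should give 2-hydroxy-4-(methoxymethoxy)-3-(3-methylbut-2-en-1-yl)benzaldehyde F1. The lithium acetylide of 12 (n-BuLi, THF, −78 °C) is added to the lithium phenoxide of F1 (pre-formed with LiHMDS) to give racemic 1-[2-hydroxy-4-(methoxymethoxy)-3-(3-methylbut-2-en-1-yl)phenyl]-3-[4-(methoxymethoxy)-3,5-bis(3-methylbut-2-en-1-yl)phenyl]prop-2-yn-1-ol F2. MnO2 in CH2Cl2 oxidises F2 to ynone 14, which is treated at once with Et2NH in EtOH so that it passes through enaminone 15 and rejoins the route at flavone 16.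

Step 9. The reduction may fail through insufficient facial discrimination by the ligand at the aryl-substituted, vinylogous-ester β-carbon. It may also fail through slow hydride transfer with competing 1,2-reduction, or through opening of the enolate before it is protonated. The fallback separates reduction from stereocontrol and sets out from 16. Non-selective 1,4-reduction with LiBH(s-Bu)3 (THF, −78 °C) should give racemic 7,4'-bis(methoxymethoxy)-8,3',5'-tris(3-methylbut-2-en-1-yl)flavanone F3. Kinetic resolution by Noyori-type asymmetric transfer hydrogenation with RuCl[(R,R)-TsDPEN](p-cymene) and HCO2H/Et3N is expected to reduce the 2R enantiomer faster. The reduction product is the cis alcohol (2R,4R)-7,4'-bis(methoxymethoxy)-8,3',5'-tris(3-methylbut-2-en-1-yl)flavan-4-ol F4, from which the untouched 2S ketone is separated by chromatography; the route is rejoined at 17.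

Step 6. The double Stille coupling may suffer from bond formation at the γ-carbon of the prenyl stannane, which would give reverse-prenyl isomers. It may also stall after the first coupling next to the MOM ether. The fallback removes the regiochemical question and sets out from 9. Two-fold Stille coupling with allyltributylstannane (Pd(PPh3)4, DMF, 100 °C) should give 4-(methoxymethoxy)-3,5-di(prop-2-en-1-yl)benzaldehyde F5. Two-fold cross-metathesis of F5 with 2-methylbut-2-ene 6 under the conditions of step 4 then leads back to 11.

**Further compounds**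

F1 | step 8 | 2-hydroxy-4-(methoxymethoxy)-3-(3-methylbut-2-en-1-yl)benzaldehyde | COCOc1ccc(C=O)c(O)c1CC=C(C)C
F2 | step 8 | 1-[2-hydroxy-4-(methoxymethoxy)-3-(3-methylbut-2-en-1-yl)phenyl]-3-[4-(methoxymethoxy)-3,5-bis(3-methylbut-2-en-1-yl)phenyl]prop-2-yn-1-ol (racemic) | COCOc1ccc(C(O)C#Cc2cc(CC=C(C)C)c(OCOC)c(CC=C(C)C)c2)c(O)c1CC=C(C)C
F3 | step 9 | racemic 7-(methoxymethoxy)-2-[4-(methoxymethoxy)-3,5-bis(3-methylbut-2-en-1-yl)phenyl]-8-(3-methylbut-2-en-1-yl)-2,3-dihydro-4H-chromen-4-one | CC(C)=CCc1cc(C2CC(=O)c3ccc(OCOC)c(CC=C(C)C)c3O2)cc(CC=C(C)C)c1OCOC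
F4 | step 9 | (2R,4R)-7-(methoxymethoxy)-2-[4-(methoxymethoxy)-3,5-bis(3-methylbut-2-en-1-yl)phenyl]-8-(3-methylbut-2-en-1-yl)-3,4-dihydro-2H-chromen-4-ol | CC(C)=CCc1cc([C@H]2C[C@@H](O)c3ccc(OCOC)c(CC=C(C)C)c3O2)cc(CC=C(C)C)c1OCOC
F5 | step 6 | 4-(methoxymethoxy)-3,5-di(prop-2-en-1-yl)benzaldehyde | COCOc1c(CC=C)cc(C=O)cc1CC=C
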